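Everything rests on the 2,3-dihydrobenzofuran of the right-hand half: its O1–C7a and C3–C3a bonds leave neighbouring carbons of the benzo ring, while C2, C3 and the CH2OH map onto an erythro 1-aryl-2,3-epoxypropan-1-ol. In one operation the alkoxide of this epoxy alcohol adds to a 3-silylaryne (from a 2,6-bis(trimethylsilyl)aryl triflate) to form O1–C7a, and the aryl anion so formed opens the epoxide 5-exo to form C3a–C3, giving the trans ring and the free CH2O−. Silicon beside the triple bond steers oxygen to C7a and is later exchanged for the 7-methoxy group. Lactone enolate alkylation, an Evans aldol for the keto alcohol and hydrogenolysis finish the synthesis.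

Key step: step 6

Assumption: in step 13 the (S,S)-enantiomer of MOD-DIOP is taken to deliver the (R)-acid 24; if the sense proves opposite, the (R,R)-ligand is used.
Assumption: compounds 1, 2, 5, 20, 22 and 27, and the 3-bromo-4-fluoro-5-methoxybenzaldehyde used in one fallback, are taken as purchasable.

Step 1
Reactants: 1 4-(benzyloxy)-3-methoxybenzaldehyde; 2 vinylmagnesium bromide
Product: 3 (±)-1-[4-(benzyloxy)-3-methoxyphenyl]prop-2-en-1-ol
Conditions: THF, 0 °C; aq. NH4Cl
Reagents that add atoms: none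
Why: Grignard 1,2-addition to the aldehyde should give the racemic secondary allylic alcohol needed for kinetic resolution.

Step 2
Reactants: 3 (±)-1-[4-(benzyloxy)-3-methoxyphenyl]prop-2-en-1-ol
Product: 4 (R)-[4-(benzyloxy)-3-methoxyphenyl][(2S)-oxiran-2-yl]methanol (erythro)
Conditions: Ti(O-i-Pr)4, D-(−)-diisopropyl tartrate, t-BuOOH (0.6 equiv), 4 Å MS, CH2Cl2, −20 °C
Reagents that add atoms: tert-butyl hydroperoxide, CC(C)(C)OO
Why: Sharpless kinetic resolution, in which the D-tartrate catalyst should epoxidise (S)-3 fast and erythro-selectively (the titanium-bound hydroxyl delivers oxygen to one alkene face; the carbinol descriptor becomes R only because the oxirane carbon outranks the aryl group) while (R)-3 is left behind.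

Step 3
Reactants: 5 3,5-dibromo-4-hydroxybenzaldehyde
Product: 6 2,6-dibromo-4-(1,3-dioxolan-2-yl)phenol
Conditions: ethylene glycol, p-TsOH (cat.), toluene, reflux (Dean–Stark)
Reagents that add atoms: ethylene glycol, OCCO
Why: Acid-catalysed acetalisation should mask the aldehyde against the organolithium, fluoride and alkoxide chemistry that follows.

Step 4
Reactants: 6 2,6-dibromo-4-(1,3-dioxolan-2-yl)phenol
Product: 9 4-(1,3-dioxolan-2-yl)-2,6-bis(trimethylsilyl)phenol, via aryl silyl ether 7 (not isolated), via tris-silylated ether 8 (not isolated)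
Conditions: HN(SiMe3)2, THF, 65 °C, evaporate; n-BuLi (2.2 equiv), THF, −78 → 0 °C; Me3SiCl (2.5 equiv), −78 °C → rt; K2CO3, MeOH, rt
Reagents that add atoms: hexamethyldisilazane, C[Si](C)(C)N[Si](C)(C)C; chlorotrimethylsilane, C[Si](C)(C)Cl
Why: The first bromine–lithium exchange should trigger a retro-Brook 1,3-shift of silicon from oxygen to carbon, the second exchange gives the ortho-lithiated phenoxide that chlorotrimethylsilane silylates, and methanolysis cleaves only the O–Si bond.

Step 5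
Reactants: 9 4-(1,3-dioxolan-2-yl)-2,6-bis(trimethylsilyl)phenol
Product: 10 4-(1,3-dioxolan-2-yl)-2,6-bis(trimethylsilyl)phenyl trifluoromethanesulfonate
Conditions: n-BuLi, Et2O, 0 °C; Tf2O, 0 °C → rt
Reagents that add atoms: trifluoromethanesulfonic anhydride, O=S(=O)(OS(=O)(=O)C(F)(F)F)C(F)(F)F
Why: O-Sulfonylation of the hindered lithium phenoxide should give a symmetric ortho-silylaryl triflate from which fluoride can release only one aryne.

Step 6
Reactants: 4 (R)-[4-(benzyloxy)-3-methoxyphenyl][(2S)-oxiran-2-yl]methanol; 10 4-(1,3-dioxolan-2-yl)-2,6-bis(trimethylsilyl)phenyl trifluoromethanesulfonate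
Product: 14 (2S,3R)-3-[(benzyloxy)methyl]-2-[4-(benzyloxy)-3-methoxyphenyl]-5-(1,3-dioxolan-2-yl)-7-(trimethylsilyl)-2,3-dihydro-1-benzofuran, via sodium alkoxide 11 (not isolated), via silylaryne 12 (not isolated), via cyclised alkoxide 13 (not isolated)
Conditions: 4 (1.5 equiv), NaH, THF, 0 °C, 15 min; then 10, KF, 18-crown-6, THF, 0 °C → rt; then BnBr, n-Bu4NI, rt
Reagents that add atoms: benzyl bromide, BrCc1ccccc1
Why: Proposed new method: fluoride removes one SiMe3 group and the triflate of 10 to give the 3-silylaryne 12; the alkoxide oxygen of 11 adds to the aryne carbon next to silicon (future C7a), and the aryl carbanion left on the neighbouring carbon (future C3a) attacks the internal epoxide carbon in an SN2 5-exo-tet closure that forms the dihydrofuran ring and frees the primary alkoxide 13, which is benzylated in the same flask. The closest known reaction types are the ortho-selective addition of primary amines to 3-silylbenzynes, aryne annulations in which a heteroatom nucleophile carries the electrophile that traps the aryl anion, and the Parham-type cyclisation of ortho-lithiated aryl glycidyl ethers to 2,3-dihydrobenzofuran-3-methanols. The side of addition is set by the group beside the triple bond: electropositive silicon widens the internal angle at the adjacent aryne carbon and disfavours a carbanion next to it, so oxygen should go ortho to silicon (an oxygen nucleophile with one substituent is sterically comparable to a primary amine), whereas a 7-methoxy group at this stage would send oxygen to the wrong carbon. C2 keeps the carbinol configuration of 4 because its C–O bond is untouched, and C3 is formed with inversion at the epoxide carbon, so the erythro epoxy alcohol can give only the trans-(2S,3R) ring. The step needs 5-exo rather than 6-endo opening (favoured by the short tether, as in the glycidyl ether precedent) and an aprotic medium (preformed alkoxide, KF/18-crown-6 in THF) so that the aryl anion is not protonated; the alkoxide is made cold and used at once to suppress Payne rearrangement.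

Step 7
Reactants: 14 (2S,3R)-3-[(benzyloxy)methyl]-2-[4-(benzyloxy)-3-methoxyphenyl]-5-(1,3-dioxolan-2-yl)-7-(trimethylsilyl)-2,3-dihydro-1-benzofuran
Product: 15 (2S,3R)-3-[(benzyloxy)methyl]-2-[4-(benzyloxy)-3-methoxyphenyl]-5-(1,3-dioxolan-2-yl)-7-iodo-2,3-dihydro-1-benzofuran
Conditions: ICl, NaHCO3, CH2Cl2, −78 °C
Reagents that add atoms: iodine monochloride, ClI
Why: Electrophilic ipso-iododesilylation at the silicon-bearing carbon, activated by the ortho ring oxygen and the β-silicon effect, should be much faster than C–H iodination of the other electron-rich rings at low temperature.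

Step 8
Reactants: 15 (2S,3R)-3-[(benzyloxy)methyl]-2-[4-(benzyloxy)-3-methoxyphenyl]-5-(1,3-dioxolan-2-yl)-7-iodo-2,3-dihydro-1-benzofuran
Product: 16 (2S,3R)-3-[(benzyloxy)methyl]-2-[4-(benzyloxy)-3-methoxyphenyl]-5-(1,3-dioxolan-2-yl)-7-methoxy-2,3-dihydro-1-benzofuran
Conditions: CuI (10 mol %), 3,4,7,8-tetramethyl-1,10-phenanthroline, Cs2CO3, MeOH/toluene, 110 °C
Reagents that add atoms: methanol, CO
Why: Ullmann-type copper-catalysed C–O coupling of the aryl iodide with methanol should install the 7-methoxy group; the substrate has no base-labile stereocentre.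

Step 9
Reactants: 16 (2S,3R)-3-[(benzyloxy)methyl]-2-[4-(benzyloxy)-3-methoxyphenyl]-5-(1,3-dioxolan-2-yl)-7-methoxy-2,3-dihydro-1-benzofuran
Product: 18 [(2S,3R)-3-[(benzyloxy)methyl]-2-[4-(benzyloxy)-3-methoxyphenyl]-7-methoxy-2,3-dihydro-1-benzofuran-5-yl]methanol, via aldehyde 17 (not isolated)
Conditions: 1 M HCl, THF, rt; NaHCO3; NaBH4, MeOH, 0 °C
Reagents that add atoms: water, O
Why: Mild acetal hydrolysis followed by borohydride reduction of the aldehyde in the same flask should give the benzylic alcohol without touching the benzyl ethers or the dihydrobenzofuran.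

Step 10
Reactants: 18 [(2S,3R)-3-[(benzyloxy)methyl]-2-[4-(benzyloxy)-3-methoxyphenyl]-7-methoxy-2,3-dihydro-1-benzofuran-5-yl]methanol
Product: 19 (2S,3R)-3-[(benzyloxy)methyl]-2-[4-(benzyloxy)-3-methoxyphenyl]-5-(bromomethyl)-7-methoxy-2,3-dihydro-1-benzofuran
Conditions: CBr4, PPh3, CH2Cl2, 0 °C; used crude
Reagents that add atoms: carbon tetrabromide, BrC(Br)(Br)Br
Why: The Appel reaction should convert the only free alcohol into the reactive benzylic bromide under neutral conditions.

Step 11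
Reactants: 20 3-bromo-4-hydroxy-5-methoxybenzaldehyde (5-bromovanillin)
Product: 21 4-(benzyloxy)-3-bromo-5-methoxybenzaldehyde
Conditions: BnBr, K2CO3, DMF, rt
Reagents that add atoms: benzyl bromide, BrCc1ccccc1
Why: Williamson etherification should protect the phenol as the benzyl ether used throughout.

Step 12
Reactants: 21 4-(benzyloxy)-3-bromo-5-methoxybenzaldehyde; 22 dimethyl succinate
Product: 23 (E)-4-[4-(benzyloxy)-3-bromo-5-methoxyphenyl]-3-(methoxycarbonyl)but-3-enoic acid
Conditions: NaOMe, MeOH, reflux; then aq. HCl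
Reagents that add atoms: none
Why: Stobbe condensation (aldol addition, lactonisation and eliminative ring opening) should give the (E)-arylidene succinic half-ester.

Step 13
Reactants: 23 (E)-4-[4-(benzyloxy)-3-bromo-5-methoxyphenyl]-3-(methoxycarbonyl)but-3-enoic acid
Product: 24 (R)-4-[4-(benzyloxy)-3-bromo-5-methoxyphenyl]-3-(methoxycarbonyl)butanoic acid
Conditions: H2 (1–5 atm), [Rh(cod)2]BF4 (1 mol %), (S,S)-MOD-DIOP, Et3N, MeOH, rt
Reagents that add atoms: none
Why: Carboxylate-directed asymmetric hydrogenation of the itaconate-type alkene with the chiral rhodium diphosphine catalyst should set the future lactone C4 centre as R without touching the aryl bromide or benzyl ether.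

Step 14
Reactants: 24 (R)-4-[4-(benzyloxy)-3-bromo-5-methoxyphenyl]-3-(methoxycarbonyl)butanoic acid
Product: 25 (R)-4-[4-(benzyloxy)-3-bromo-5-methoxybenzyl]dihydrofuran-2(3H)-one
Conditions: KOH, EtOH; CaCl2, NaBH4, EtOH, −10 °C → rt; then 2 M HCl
Reagents that add atoms: none
Why: Ca(BH4)2 formed in the flask should reduce the ester but not the carboxylate, and acidification lactonises the hydroxy acid with the stereocentre untouched.

Step 15
Reactants: 25 (R)-4-[4-(benzyloxy)-3-bromo-5-methoxybenzyl]dihydrofuran-2(3H)-one; 19 (2S,3R)-3-[(benzyloxy)methyl]-2-[4-(benzyloxy)-3-methoxyphenyl]-5-(bromomethyl)-7-methoxy-2,3-dihydro-1-benzofuran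
Product: 26 (3R,4R)-4-[4-(benzyloxy)-3-bromo-5-methoxybenzyl]-3-{[(2S,3R)-3-[(benzyloxy)methyl]-2-[4-(benzyloxy)-3-methoxyphenyl]-7-methoxy-2,3-dihydro-1-benzofuran-5-yl]methyl}dihydrofuran-2(3H)-one
Conditions: LiN(SiMe3)2, THF, −78 °C; then 19, HMPA, −78 → −40 °C
Reagents that add atoms: none
Why: Alkylation of the lactone lithium enolate should occur anti to the C4 benzyl group, giving the trans-(3R,4R) lactone that is also the thermodynamic isomer.

Step 16
Reactants: 27 (R)-3-acetyl-4-benzyl-1,3-oxazolidin-2-one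
Product: 28 (R)-4-benzyl-3-[1-(trimethylsilyloxy)ethenyl]-1,3-oxazolidin-2-one
Conditions: LiN(SiMe3)2, Me3SiCl, THF, −78 °C → rt; filter, concentrate
Reagents that add atoms: chlorotrimethylsilane, C[Si](C)(C)Cl
Why: In situ O-silylation of the imide enolate should give the silyl enolate needed for a base-free arylation.

Step 17
Reactants: 26 the bromoaryl trans-lactone; 28 (R)-4-benzyl-3-[1-(trimethylsilyloxy)ethenyl]-1,3-oxazolidin-2-one
Product: 29 (R)-4-benzyl-3-{[2-(benzyloxy)-3-methoxy-5-({(3R,4R)-4-{[(2S,3R)-3-[(benzyloxy)methyl]-2-[4-(benzyloxy)-3-methoxyphenyl]-7-methoxy-2,3-dihydro-1-benzofuran-5-yl]methyl}-5-oxotetrahydrofuran-3-yl}methyl)phenyl]acetyl}-1,3-oxazolidin-2-one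
Conditions: Pd(dba)2 (5 mol %), P(t-Bu)3 (10 mol %), ZnF2 (0.5 equiv), DMF, 80 °C
Reagents that add atoms: none
Why: Palladium-catalysed α-arylation of the imide silyl enolate, activated by ZnF2 under nearly neutral conditions, should replace the bromide by the acyl-oxazolidinone CH2 unit without enolising the lactone.

Step 18
Reactants: 29 the arylacetyl oxazolidinone; 1 4-(benzyloxy)-3-methoxybenzaldehyde
Product: 30 (4R)-4-benzyl-3-[(2R,3R)-3-[4-(benzyloxy)-3-methoxyphenyl]-3-hydroxy-2-(aryl)propanoyl]-1,3-oxazolidin-2-one, aryl being the 2-(benzyloxy)-3-methoxy-5-(lactonylmethyl)phenyl group of 29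
Conditions: n-Bu2BOTf, i-Pr2NEt, CH2Cl2, −78 → 0 °C; then 1, −78 → 0 °C; pH 7 buffer, MeOH, 30% H2O2
Reagents that add atoms: none
Why: Evans syn-aldol, in which the (Z)-boron enolate of the imide (enolised selectively over the lactone) reacts through a Zimmerman–Traxler chair on the face away from the auxiliary benzyl group, so the (R)-auxiliary should set the α-aryl centre as 2R, which is the S centre of the target once the carbonyl priorities change.

Step 19
Reactants: 30 the syn-aldol imide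
Product: 31 (1R,2S)-1-[4-(benzyloxy)-3-methoxyphenyl]-2-(aryl)propane-1,3-diol, aryl as in 30
Conditions: NaBH4, THF/H2O (4:1), 0 °C
Reagents that add atoms: none
Why: Borohydride should reduce the activated exocyclic imide carbonyl to the primary alcohol and release the auxiliary faster than it attacks the γ-lactone, leaving both stereocentres of the aldol unit untouched.

Step 20
Reactants: 31 the 1,3-diol
Product: 32 (S)-1-[4-(benzyloxy)-3-methoxyphenyl]-3-hydroxy-2-(aryl)propan-1-one, aryl as in 30 (tetrabenzyl ether of the target)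
Conditions: MnO2 (activated, excess), CH2Cl2, rt
Reagents that add atoms: none
Why: Activated MnO2 should oxidise only the electron-rich secondary benzylic alcohol, leaving the primary alcohol alone and, under neutral heterogeneous conditions, not epimerising the α-aryl centre.

Step 21
Reactants: 32 the tetrabenzyl ether
Product: 33 CNP0111438.1 (target)
Conditions: H2 (1 atm), 10% Pd/C, EtOAc/EtOH, rt
Reagents that add atoms: none
Why: Neutral hydrogenolysis should cleave the three aryl benzyl ethers and the alkyl benzyl ether without base or acid, so the labile α-aryl β-hydroxy ketone centre keeps its configuration.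

Compound list
1 | 4-(benzyloxy)-3-methoxybenzaldehyde | COc1cc(C=O)ccc1OCc1ccccc1 | starting material
2 | vinylmagnesium bromide | C=C[Mg]Br | starting material
3 | (±)-1-[4-(benzyloxy)-3-methoxyphenyl]prop-2-en-1-ol | C=CC(O)c1ccc(OCc2ccccc2)c(OC)c1 | intermediate
4 | (R)-[4-(benzyloxy)-3-methoxyphenyl][(2S)-oxiran-2-yl]methanol | O[C@H](c1ccc(OCc2ccccc2)c(OC)c1)[C@@H]1CO1 | intermediate
5 | 3,5-dibromo-4-hydroxybenzaldehyde | O=Cc1cc(Br)c(O)c(Br)c1 | starting material
6 | 2,6-dibromo-4-(1,3-dioxolan-2-yl)phenol | Oc1c(Br)cc(cc1Br)C1OCCO1 | intermediate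
7 | [2,6-dibromo-4-(1,3-dioxolan-2-yl)phenoxy]trimethylsilane | C[Si](C)(C)Oc1c(Br)cc(cc1Br)C1OCCO1 | intermediate
8 | [4-(1,3-dioxolan-2-yl)-2,6-bis(trimethylsilyl)phenoxy]trimethylsilane | C[Si](C)(C)Oc1c([Si](C)(C)C)cc(cc1[Si](C)(C)C)C1OCCO1 | intermediate
9 | 4-(1,3-dioxolan-2-yl)-2,6-bis(trimethylsilyl)phenol | Oc1c([Si](C)(C)C)cc(cc1[Si](C)(C)C)C1OCCO1 | intermediate
10 | 4-(1,3-dioxolan-2-yl)-2,6-bis(trimethylsilyl)phenyl trifluoromethanesulfonate | FC(F)(F)S(=O)(=O)Oc1c([Si](C)(C)C)cc(cc1[Si](C)(C)C)C1OCCO1 | intermediate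
11 | sodium (R)-[4-(benzyloxy)-3-methoxyphenyl][(2S)-oxiran-2-yl]methanolate | [Na+].[O-][C@H](c1ccc(OCc2ccccc2)c(OC)c1)[C@@H]1CO1 | intermediate
12 | 5-(1,3-dioxolan-2-yl)-3-(trimethylsilyl)benzyne | C[Si](C)(C)C1=CC(C2OCCO2)=CC#C1 | intermediate
13 | sodium [(2S,3R)-2-[4-(benzyloxy)-3-methoxyphenyl]-5-(1,3-dioxolan-2-yl)-7-(trimethylsilyl)-2,3-dihydro-1-benzofuran-3-yl]methanolate | O1CCOC1c1cc([Si](C)(C)C)c2c(c1)[C@H](C[O-])[C@@H](c1ccc(OCc3ccccc3)c(OC)c1)O2.[Na+] | intermediate
14 | (2S,3R)-3-[(benzyloxy)methyl]-2-[4-(benzyloxy)-3-methoxyphenyl]-5-(1,3-dioxolan-2-yl)-7-(trimethylsilyl)-2,3-dihydro-1-benzofuran | O1CCOC1c1cc([Si](C)(C)C)c2c(c1)[C@H](COCc1ccccc1)[C@@H](c1ccc(OCc3ccccc3)c(OC)c1)O2 | intermediate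
15 | (2S,3R)-3-[(benzyloxy)methyl]-2-[4-(benzyloxy)-3-methoxyphenyl]-5-(1,3-dioxolan-2-yl)-7-iodo-2,3-dihydro-1-benzofuran | O1CCOC1c1cc(I)c2c(c1)[C@H](COCc1ccccc1)[C@@H](c1ccc(OCc3ccccc3)c(OC)c1)O2 | intermediate
16 | (2S,3R)-3-[(benzyloxy)methyl]-2-[4-(benzyloxy)-3-methoxyphenyl]-5-(1,3-dioxolan-2-yl)-7-methoxy-2,3-dihydro-1-benzofuran | O1CCOC1c1cc(OC)c2c(c1)[C@H](COCc1ccccc1)[C@@H](c1ccc(OCc3ccccc3)c(OC)c1)O2 | intermediate
17 | (2S,3R)-3-[(benzyloxy)methyl]-2-[4-(benzyloxy)-3-methoxyphenyl]-7-methoxy-2,3-dihydro-1-benzofuran-5-carbaldehyde | O=Cc1cc(OC)c2c(c1)[C@H](COCc1ccccc1)[C@@H](c1ccc(OCc3ccccc3)c(OC)c1)O2 | intermediate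
18 | [(2S,3R)-3-[(benzyloxy)methyl]-2-[4-(benzyloxy)-3-methoxyphenyl]-7-methoxy-2,3-dihydro-1-benzofuran-5-yl]methanol | OCc1cc(OC)c2c(c1)[C@H](COCc1ccccc1)[C@@H](c1ccc(OCc3ccccc3)c(OC)c1)O2 | intermediate
19 | (2S,3R)-3-[(benzyloxy)methyl]-2-[4-(benzyloxy)-3-methoxyphenyl]-5-(bromomethyl)-7-methoxy-2,3-dihydro-1-benzofuran | BrCc1cc(OC)c2c(c1)[C@H](COCc1ccccc1)[C@@H](c1ccc(OCc3ccccc3)c(OC)c1)O2 | intermediate
20 | 3-bromo-4-hydroxy-5-methoxybenzaldehyde (5-bromovanillin) | COc1cc(C=O)cc(Br)c1O | starting material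
21 | 4-(benzyloxy)-3-bromo-5-methoxybenzaldehyde | COc1cc(C=O)cc(Br)c1OCc1ccccc1 | intermediate
22 | dimethyl succinate | COC(=O)CCC(=O)OC | starting material
23 | (E)-4-[4-(benzyloxy)-3-bromo-5-methoxyphenyl]-3-(methoxycarbonyl)but-3-enoic acid | COC(=O)/C(CC(=O)O)=C/c1cc(OC)c(OCc2ccccc2)c(Br)c1 | intermediate
24 | (R)-4-[4-(benzyloxy)-3-bromo-5-methoxyphenyl]-3-(methoxycarbonyl)butanoic acid | COC(=O)[C@@H](CC(=O)O)Cc1cc(OC)c(OCc2ccccc2)c(Br)c1 | intermediate
25 | (R)-4-[4-(benzyloxy)-3-bromo-5-methoxybenzyl]dihydrofuran-2(3H)-one | O=C1C[C@@H](Cc2cc(OC)c(OCc3ccccc3)c(Br)c2)CO1 | intermediate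
26 | (3R,4R)-4-[4-(benzyloxy)-3-bromo-5-methoxybenzyl]-3-{[(2S,3R)-3-[(benzyloxy)methyl]-2-[4-(benzyloxy)-3-methoxyphenyl]-7-methoxy-2,3-dihydro-1-benzofuran-5-yl]methyl}dihydrofuran-2(3H)-one | Brc1cc(C[C@H]2COC(=O)[C@@H]2Cc2cc(OC)c3c(c2)[C@H](COCc2ccccc2)[C@@H](c2ccc(OCc4ccccc4)c(OC)c2)O3)cc(OC)c1OCc1ccccc1 | intermediate
27 | (R)-3-acetyl-4-benzyl-1,3-oxazolidin-2-one | CC(=O)N1[C@H](Cc2ccccc2)COC1=O | starting material
28 | (R)-4-benzyl-3-[1-(trimethylsilyloxy)ethenyl]-1,3-oxazolidin-2-one | C=C(O[Si](C)(C)C)N1[C@H](Cc2ccccc2)COC1=O | intermediate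
29 | arylacetyl oxazolidinone (26 with Br replaced by CH2C(=O)-[(R)-4-benzyl-2-oxo-1,3-oxazolidin-3-yl]) | O=C(Cc1cc(C[C@H]2COC(=O)[C@@H]2Cc2cc(OC)c3c(c2)[C@H](COCc2ccccc2)[C@@H](c2ccc(OCc4ccccc4)c(OC)c2)O3)cc(OC)c1OCc1ccccc1)N1[C@H](Cc2ccccc2)COC1=O | intermediate
30 | syn-aldol imide, (2R,3R) in the propanoyl chain | O=C(N1[C@H](Cc2ccccc2)COC1=O)[C@H](c1cc(C[C@H]2COC(=O)[C@@H]2Cc2cc(OC)c3c(c2)[C@H](COCc2ccccc2)[C@@H](c2ccc(OCc4ccccc4)c(OC)c2)O3)cc(OC)c1OCc1ccccc1)[C@@H](O)c1ccc(OCc2ccccc2)c(OC)c1 | intermediate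
31 | (1R,2S)-1,3-diol | OC[C@H](c1cc(C[C@H]2COC(=O)[C@@H]2Cc2cc(OC)c3c(c2)[C@H](COCc2ccccc2)[C@@H](c2ccc(OCc4ccccc4)c(OC)c2)O3)cc(OC)c1OCc1ccccc1)[C@@H](O)c1ccc(OCc2ccccc2)c(OC)c1 | intermediate
32 | (S)-β-hydroxy ketone, tetrabenzyl ether of the target | OC[C@H](c1cc(C[C@H]2COC(=O)[C@@H]2Cc2cc(OC)c3c(c2)[C@H](COCc2ccccc2)[C@@H](c2ccc(OCc4ccccc4)c(OC)c2)O3)cc(OC)c1OCc1ccccc1)C(=O)c1ccc(OCc2ccccc2)c(OC)c1 | intermediate
33 | CNP0111438.1 | COc1cc(C(=O)[C@H](CO)c2cc(C[C@H]3COC(=O)[C@@H]3Cc3cc(OC)c4c(c3)[C@H](CO)[C@@H](c3ccc(O)c(OC)c3)O4)cc(OC)c2O)ccc1O | target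

Total step count: 21. Longest linear sequence: 14 steps (from 5 through steps 3–10, 15 and 17–21).

Steps most likely to fail, in order of risk:

Step 6 (key step). The alkoxide may add at the aryne carbon remote from silicon if steric hindrance outweighs the electronic bias. The epoxy alkoxide may undergo Payne rearrangement before it meets the aryne, the aryl anion may be protonated before it closes the ring, or the cyclised primary alkoxide may add to a second aryne. The fallback uses known chemistry and makes the two bonds in separate operations; it sets out from 4 and returns at 18. The sodium alkoxide of 4 (NaH, DMF, 0 °C) displaces fluoride from 3-bromo-4-fluoro-5-methoxybenzaldehyde (COc1cc(C=O)cc(Br)c1F) in an SNAr reaction para to the formyl group, with retention at the carbinol, to give the aryl ether aldehyde F1. NaBH4 in MeOH gives the benzylic alcohol F2, and TBSCl/imidazole gives its silyl ether F3. n-BuLi in THF at −78 °C (bromine–lithium exchange, then Parham-type 5-exo opening of the epoxide) followed by BnBr/HMPA gives the 7-methoxy dihydrobenzofuran silyl ether F4, whose regiochemistry is fixed by the positions of fluorine and bromine. n-Bu4NF then gives 18.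

Step 17. Oxidative addition at the ortho-alkoxy aryl bromide may be slow, and the acetyl-imide silyl enolate may desilylate or self-condense before it couples. The fallback installs the auxiliary stepwise; it sets out from 26 and returns at 29. Coupling of 26 with the Reformatsky reagent BrZnCH2CO2t-Bu (Pd2(dba)3, XPhos, THF, 60 °C) gives the tert-butyl arylacetate F5. Me3SiOTf/2,6-lutidine followed by aqueous work-up gives the arylacetic acid F6. Mixed-anhydride formation (t-BuCOCl, Et3N) and acylation of (R)-4-benzyl-1,3-oxazolidin-2-one in the presence of LiCl then give 29.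

Step 19. Hydride may also attack the lactone, and the basic medium may induce retro-aldol cleavage. The fallback separates auxiliary removal from reduction; it sets out from 30 and returns at 31. LiOH/H2O2 in THF/H2O at 0 °C cleaves the auxiliary to the β-hydroxy acid F7 (any opened lactone closes again on acidification). BH3·SMe2 in THF at 0 °C then reduces the carboxylic acid in preference to the lactone to give 31.

Further compounds
F1 | step 6 | 3-bromo-4-{(R)-[4-(benzyloxy)-3-methoxyphenyl][(2S)-oxiran-2-yl]methoxy}-5-methoxybenzaldehyde | O=Cc1cc(OC)c(O[C@H](c2ccc(OCc3ccccc3)c(OC)c2)[C@@H]2CO2)c(Br)c1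
F2 | step 6 | (3-bromo-4-{(R)-[4-(benzyloxy)-3-methoxyphenyl][(2S)-oxiran-2-yl]methoxy}-5-methoxyphenyl)methanol | OCc1cc(OC)c(O[C@H](c2ccc(OCc3ccccc3)c(OC)c2)[C@@H]2CO2)c(Br)c1
F3 | step 6 | tert-butyldimethylsilyl ether of F2 | CC(C)(C)[Si](C)(C)OCc1cc(OC)c(O[C@H](c2ccc(OCc3ccccc3)c(OC)c2)[C@@H]2CO2)c(Br)c1
F4 | step 6 | (2S,3R)-3-[(benzyloxy)methyl]-2-[4-(benzyloxy)-3-methoxyphenyl]-5-{[(tert-butyldimethylsilyl)oxy]methyl}-7-methoxy-2,3-dihydro-1-benzofuran | CC(C)(C)[Si](C)(C)OCc1cc(OC)c2c(c1)[C@H](COCc1ccccc1)[C@@H](c1ccc(OCc3ccccc3)c(OC)c1)O2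
F5 | step 17 | tert-butyl arylacetate (26 with Br replaced by CH2CO2t-Bu) | CC(C)(C)OC(=O)Cc1cc(C[C@H]2COC(=O)[C@@H]2Cc2cc(OC)c3c(c2)[C@H](COCc2ccccc2)[C@@H](c2ccc(OCc4ccccc4)c(OC)c2)O3)cc(OC)c1OCc1ccccc1
F6 | step 17 | arylacetic acid (26 with Br replaced by CH2CO2H) | OC(=O)Cc1cc(C[C@H]2COC(=O)[C@@H]2Cc2cc(OC)c3c(c2)[C@H](COCc2ccccc2)[C@@H](c2ccc(OCc4ccccc4)c(OC)c2)O3)cc(OC)c1OCc1ccccc1
F7 | step 19 | (2R,3R)-β-hydroxy acid (30 without the auxiliary) | OC(=O)[C@H](c1cc(C[C@H]2COC(=O)[C@@H]2Cc2cc(OC)c3c(c2)[C@H](COCc2ccccc2)[C@@H](c2ccc(OCc4ccccc4)c(OC)c2)O3)cc(OC)c1OCc1ccccc1)[C@@H](O)c1ccc(OCc2ccccc2)c(OC)c1
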